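**Strategy.** The plan disconnects the aryl ether bond O1–C7a of the dihydrobenzofuran. An Evans syn-aldol first sets C2 and C3 in an open-chain 1-aryl-2-(2-bromo-3-methoxyphenyl)propane-1,3-diol whose primary oxygen is silylated. Palladium-catalysed intramolecular etherification then closes the furan ring in one operation without touching either stereocentre, so the syn diol becomes the 2,3-trans ring. The step exploits that O1 sits on benzylic C2, two carbons from C3a, so the alkoxide reaches the neighbouring brominated C7a of ring A (the benzo ring) through a six-membered palladacycle. C5, the only unhindered C–H of ring A, is then borylated and coupled with the allylic chain, and a double Mitsunobu esterification completes the target.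

Key step: step 6

Remark: (2-bromo-3-methoxyphenyl)acetic acid and (E)-3-iodoprop-2-en-1-ol are taken as catalogue compounds; atoms are numbered as in 2,3-dihydrobenzofuran (O1, C2, C3, C3a, C4 to C7, C7a), and ring B is the aryl group on C2.

**Step 1**
Reactants: 1 syringaldehyde (4-hydroxy-3,5-dimethoxybenzaldehyde)
Product: 2 3,5-dimethoxy-4-(triisopropylsilyloxy)benzaldehyde
Conditions: TIPSCl, imidazole, DMAP (cat.), DMF, rt
Reagents that add atoms: triisopropylsilyl chloride (TIPSCl), CC(C)[Si](Cl)(C(C)C)C(C)C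
Why: Imidazole-assisted O-silylation of the phenol; the hindered TIPS ether should survive the boron aldol, hydride, carbonate and phosphate steps and fall to fluoride at the end.

**Step 2**
Reactants: 3 (2-bromo-3-methoxyphenyl)acetic acid; 4 (S)-4-benzyloxazolidin-2-one
Product: 6 (S)-4-benzyl-3-[(2-bromo-3-methoxyphenyl)acetyl]oxazolidin-2-one, via mixed pivalic anhydride 5 (not isolated)
Conditions: t-BuCOCl, Et3N, THF, −20 °C; then LiCl, 4, −20 °C to rt
Reagents that add atoms: none
Why: N-Acylation of the oxazolidinone through the mixed pivalic anhydride under LiCl/Et3N activation avoids strong base next to the aryl bromide; no stereocentre is formed.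

**Step 3**
Reactants: 6 (S)-4-benzyl-3-[(2-bromo-3-methoxyphenyl)acetyl]oxazolidin-2-one; 2 3,5-dimethoxy-4-(triisopropylsilyloxy)benzaldehyde
Product: 8 (S)-4-benzyl-3-[(2S,3S)-2-(2-bromo-3-methoxyphenyl)-3-hydroxy-3-(3,5-dimethoxy-4-triisopropylsilyloxyphenyl)propanoyl]oxazolidin-2-one, via dibutylboron Z-enolate 7 (not isolated)
Conditions: n-Bu2BOTf, i-Pr2NEt, CH2Cl2, −78 to 0 °C; then 2, −78 to 0 °C; pH 7 buffer, MeOH, H2O2, 0 °C
Reagents that add atoms: none
Why: Evans syn-aldol reaction: the Z-boron enolate adds through a Zimmerman–Traxler chair on the enolate face away from the benzyl group of the auxiliary, which should set both new stereocentres as (2S,3S), syn.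

**Step 4**
Reactants: 8 the syn-aldol adduct
Product: 9 (1S,2R)-2-(2-bromo-3-methoxyphenyl)-1-(3,5-dimethoxy-4-triisopropylsilyloxyphenyl)propane-1,3-diol
Conditions: LiBH4, MeOH (1 equiv), THF, 0 °C
Reagents that add atoms: none
Why: Reductive cleavage of the N-acyl oxazolidinone by LiBH4 gives the primary alcohol without touching either stereocentre; the descriptor of the aryl-bearing carbon becomes R only because the priorities change.

**Step 5**
Reactants: 9 the (1S,2R)-diol
Product: 10 (1S,2R)-2-(2-bromo-3-methoxyphenyl)-1-(3,5-dimethoxy-4-triisopropylsilyloxyphenyl)-3-(triisopropylsilyloxy)propan-1-ol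
Conditions: TIPSCl (1.1 equiv), imidazole, CH2Cl2, 0 °C to rt
Reagents that add atoms: triisopropylsilyl chloride (TIPSCl), CC(C)[Si](Cl)(C(C)C)C(C)C
Why: Sterically controlled silyl ether formation: the primary hydroxyl should react far faster than the hindered benzylic one, leaving free only the oxygen that is to become O1.

**Step 6**
Reactants: 10 the bromo alcohol with the primary oxygen silylated
Product: 11 (2S,3R)-2-(3,5-dimethoxy-4-triisopropylsilyloxyphenyl)-7-methoxy-3-(triisopropylsilyloxymethyl)-2,3-dihydrobenzofuran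
Conditions: Pd(OAc)2 (5 mol %), rac-2-(di-tert-butylphosphino)-1,1'-binaphthyl (6 mol %), Cs2CO3, toluene, 80 °C
Reagents that add atoms: none
Why: Zerovalent palladium, formed in situ from Pd(OAc)2 and the bulky phosphine, inserts into the C7a–Br bond, Cs2CO3 deprotonates the C2 hydroxyl on the metal to give a six-membered aryl(alkoxo)palladium chelate, and C–O reductive elimination forms O1–C7a. The closest known reaction type is the Buchwald–Hartwig intramolecular etherification of 2-haloaryl-substituted secondary alcohols to 2,3-dihydrobenzofurans. The five-membered ring closes in a formal 5-exo-trig sense at C7a, by ring contraction of the six-membered palladacycle. No new stereocentre is created: C2 and C3 keep all their bonds, so the (1S,2R)-syn chain maps onto the (2S,3R)-trans ring. The step needs reductive elimination to outrun β-hydride elimination of the benzylic alkoxide, which the hindered electron-rich phosphine should secure, and closure through the secondary oxygen only, which the slow-migrating TIPS cap on the primary oxygen and the single C–Br bond secure.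

**Step 7**
Reactants: 11 the dihydrobenzofuran; 12 (E)-3-iodoprop-2-en-1-ol
Product: 14 (E)-3-[(2S,3R)-2-(3,5-dimethoxy-4-triisopropylsilyloxyphenyl)-7-methoxy-3-(triisopropylsilyloxymethyl)-2,3-dihydrobenzofuran-5-yl]prop-2-en-1-ol, via C5 pinacol boronate 13 (not isolated)
Conditions: [Ir(OMe)(cod)]2 (1.5 mol %), 4,4'-di-tert-butyl-2,2'-bipyridine, B2pin2, THF, 80 °C; evaporate; then 12, PdCl2(dppf) (5 mol %), aq K3PO4, DMF, 60 °C
Reagents that add atoms: none
Why: Iridium-catalysed C–H borylation is sterically controlled and should take C5, the only aromatic C–H without an ortho substituent (C4 and C6 have one, the ring B positions two), and Suzuki–Miyaura coupling with the vinyl iodide then proceeds with retention of the E geometry.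

**Step 8**
Reactants: 14 the bis-silylated allylic alcohol
Product: 15 (E)-3-[(2S,3R)-2-(4-hydroxy-3,5-dimethoxyphenyl)-3-(hydroxymethyl)-7-methoxy-2,3-dihydrobenzofuran-5-yl]prop-2-en-1-ol
Conditions: TBAF, AcOH (1:1), THF, 0 °C to rt
Reagents that add atoms: none
Why: Fluoride cleaves both silyl ethers through Si–F bond formation, and the acetic acid buffer should keep the liberated phenoxide from opening the benzylic aryl ether.

**Step 9**
Reactants: 15 the triol; 16 4-hydroxybenzoic acid (2.4 equiv)
Product: 17 quiquesetinerviusin B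
Conditions: PPh3, DIAD, THF, 0 °C to rt
Reagents that add atoms: none
Why: Mitsunobu esterification: only the carboxylic acid of 16 is acidic enough to protonate the betaine and attack the alkoxyphosphonium ions of the two primary alcohols, so the three phenols should stay free and no stereocentre is involved.

**Compound list**

1 | syringaldehyde | COc1cc(C=O)cc(OC)c1O | starting material
2 | 3,5-dimethoxy-4-(triisopropylsilyloxy)benzaldehyde | COc1cc(C=O)cc(OC)c1O[Si](C(C)C)(C(C)C)C(C)C | intermediate
3 | (2-bromo-3-methoxyphenyl)acetic acid | COc1cccc(CC(=O)O)c1Br | starting material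
4 | (S)-4-benzyloxazolidin-2-one | O=C1N[C@@H](Cc2ccccc2)CO1 | starting material
5 | (2-bromo-3-methoxyphenyl)acetic pivalic anhydride (not isolated) | COc1cccc(CC(=O)OC(=O)C(C)(C)C)c1Br | intermediate
6 | (S)-4-benzyl-3-[(2-bromo-3-methoxyphenyl)acetyl]oxazolidin-2-one | COc1cccc(CC(=O)N2[C@@H](Cc3ccccc3)COC2=O)c1Br | intermediate
7 | dibutylboron Z-enolate of 6 (not isolated) | CCCCB(CCCC)O/C(=C\c1cccc(OC)c1Br)N1[C@@H](Cc2ccccc2)COC1=O | intermediate
8 | (S)-4-benzyl-3-[(2S,3S)-2-(2-bromo-3-methoxyphenyl)-3-hydroxy-3-(3,5-dimethoxy-4-triisopropylsilyloxyphenyl)propanoyl]oxazolidin-2-one | COc1cc([C@@H](O)[C@@H](C(=O)N2[C@@H](Cc3ccccc3)COC2=O)c2cccc(OC)c2Br)cc(OC)c1O[Si](C(C)C)(C(C)C)C(C)C | intermediate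
9 | (1S,2R)-2-(2-bromo-3-methoxyphenyl)-1-(3,5-dimethoxy-4-triisopropylsilyloxyphenyl)propane-1,3-diol | COc1cc([C@@H](O)[C@@H](CO)c2cccc(OC)c2Br)cc(OC)c1O[Si](C(C)C)(C(C)C)C(C)C | intermediate
10 | (1S,2R)-2-(2-bromo-3-methoxyphenyl)-1-(3,5-dimethoxy-4-triisopropylsilyloxyphenyl)-3-(triisopropylsilyloxy)propan-1-ol | COc1cc([C@@H](O)[C@@H](CO[Si](C(C)C)(C(C)C)C(C)C)c2cccc(OC)c2Br)cc(OC)c1O[Si](C(C)C)(C(C)C)C(C)C | intermediate
11 | (2S,3R)-2-(3,5-dimethoxy-4-triisopropylsilyloxyphenyl)-7-methoxy-3-(triisopropylsilyloxymethyl)-2,3-dihydrobenzofuran | COc1cc([C@H]2Oc3c(OC)cccc3[C@@H]2CO[Si](C(C)C)(C(C)C)C(C)C)cc(OC)c1O[Si](C(C)C)(C(C)C)C(C)C | intermediate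
12 | (E)-3-iodoprop-2-en-1-ol | OC/C=C/I | starting material
13 | C5 pinacol boronate of 11 (not isolated) | COc1cc([C@H]2Oc3c(OC)cc(B4OC(C)(C)C(C)(C)O4)cc3[C@@H]2CO[Si](C(C)C)(C(C)C)C(C)C)cc(OC)c1O[Si](C(C)C)(C(C)C)C(C)C | intermediate
14 | (E)-3-[(2S,3R)-2-(3,5-dimethoxy-4-triisopropylsilyloxyphenyl)-7-methoxy-3-(triisopropylsilyloxymethyl)-2,3-dihydrobenzofuran-5-yl]prop-2-en-1-ol | COc1cc([C@H]2Oc3c(OC)cc(/C=C/CO)cc3[C@@H]2CO[Si](C(C)C)(C(C)C)C(C)C)cc(OC)c1O[Si](C(C)C)(C(C)C)C(C)C | intermediate
15 | (E)-3-[(2S,3R)-2-(4-hydroxy-3,5-dimethoxyphenyl)-3-(hydroxymethyl)-7-methoxy-2,3-dihydrobenzofuran-5-yl]prop-2-en-1-ol | COc1cc([C@H]2Oc3c(OC)cc(/C=C/CO)cc3[C@@H]2CO)cc(OC)c1O | intermediate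
16 | 4-hydroxybenzoic acid | OC(=O)c1ccc(O)cc1 | starting material
17 | quiquesetinerviusin B | COc1cc([C@H]2Oc3c(OC)cc(/C=C/COC(=O)c4ccc(O)cc4)cc3[C@@H]2COC(=O)c2ccc(O)cc2)cc(OC)c1O | target

**Step count.** Total: 9 steps. Longest linear sequence: 8 steps (steps 2 to 9, from 3 to 17).

**Steps most likely to fail**

Step 6. The palladium alkoxide may undergo β-hydride elimination, which oxidises the benzylic alcohol and reduces the C–Br bond. Reductive elimination at the doubly ortho-substituted C7a may also be slow, or base may move the primary silyl group so that the wrong oxygen closes the ring. The fallback makes the same O1–C7a bond without a metal, by intramolecular nucleophilic aromatic substitution of fluoride. It sets out from 4 and 2: commercial (2-fluoro-3-methoxyphenyl)acetic acid is taken through the conditions of steps 2 to 5. This should give in turn the mixed pivalic anhydride F1 (not isolated), the fluoro imide F2, its dibutylboron Z-enolate F3 (not isolated), the syn-aldol adduct F4, the diol F5 and the mono-TIPS ether F6. NaN(SiMe3)2 in THF/DMPU at 60 °C should then let the C2 alkoxide displace fluoride at C7a; NaF precipitates, which spares the silyl ethers. The route is rejoined at 11.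

Step 9. The phosphonium-activated, electron-rich cinnamyl alcohol may ionise, leading to SN2′ attack (branched ester) or elimination, and phenols may be O-alkylated in competition with the carboxylate. The fallback sets out from 15 and 16. Compound 16 is silylated twice (TBSCl, imidazole, DMF) to the silyl ester silyl ether F7, whose silyl ester is hydrolysed (K2CO3, aqueous THF/MeOH) to 4-(tert-butyldimethylsilyloxy)benzoic acid F8. Steglich esterification of 15 with F8 (2.1 equiv, EDC·HCl, DMAP, CH2Cl2, 0 °C), in which the two primary alcohols should react ahead of the hindered phenol, gives the bis(silyloxybenzoate) F9. KHF2 in MeOH then removes the two phenolic silyl groups and the route comes back at 17.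

Step 7. The C–H borylation may be incompletely site-selective, the boronate may be lost by protodeboronation under aqueous base, or the unprotected iodo-allyl alcohol may enter Heck-type side reactions. The fallback sets out from 13, now isolated by filtration through silica. An oxidative Heck reaction with methyl acrylate (Pd(OAc)2, 2,9-dimethyl-1,10-phenanthroline, O2 balloon, DMF, 50 °C) should give the methyl (E)-cinnamate F10. Reduction with i-Bu2AlH (CH2Cl2, −78 °C) converts the ester into the allylic alcohol and the route comes back at 14.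

**Further compounds**

F1 | step 6 | (2-fluoro-3-methoxyphenyl)acetic pivalic anhydride | COc1cccc(CC(=O)OC(=O)C(C)(C)C)c1F
F2 | step 6 | (S)-4-benzyl-3-[(2-fluoro-3-methoxyphenyl)acetyl]oxazolidin-2-one | COc1cccc(CC(=O)N2[C@@H](Cc3ccccc3)COC2=O)c1F
F3 | step 6 | dibutylboron Z-enolate of F2 | CCCCB(CCCC)O/C(=C\c1cccc(OC)c1F)N1[C@@H](Cc2ccccc2)COC1=O
F4 | step 6 | (S)-4-benzyl-3-[(2S,3S)-2-(2-fluoro-3-methoxyphenyl)-3-hydroxy-3-(3,5-dimethoxy-4-triisopropylsilyloxyphenyl)propanoyl]oxazolidin-2-one | COc1cc([C@@H](O)[C@@H](C(=O)N2[C@@H](Cc3ccccc3)COC2=O)c2cccc(OC)c2F)cc(OC)c1O[Si](C(C)C)(C(C)C)C(C)C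
F5 | step 6 | (1S,2R)-2-(2-fluoro-3-methoxyphenyl)-1-(3,5-dimethoxy-4-triisopropylsilyloxyphenyl)propane-1,3-diol | COc1cc([C@@H](O)[C@@H](CO)c2cccc(OC)c2F)cc(OC)c1O[Si](C(C)C)(C(C)C)C(C)C
F6 | step 6 | (1S,2R)-2-(2-fluoro-3-methoxyphenyl)-1-(3,5-dimethoxy-4-triisopropylsilyloxyphenyl)-3-(triisopropylsilyloxy)propan-1-ol | COc1cc([C@@H](O)[C@@H](CO[Si](C(C)C)(C(C)C)C(C)C)c2cccc(OC)c2F)cc(OC)c1O[Si](C(C)C)(C(C)C)C(C)C
F7 | step 9 | tert-butyldimethylsilyl 4-(tert-butyldimethylsilyloxy)benzoate | CC(C)(C)[Si](C)(C)OC(=O)c1ccc(O[Si](C)(C)C(C)(C)C)cc1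
F8 | step 9 | 4-(tert-butyldimethylsilyloxy)benzoic acid | CC(C)(C)[Si](C)(C)Oc1ccc(C(=O)O)cc1
F9 | step 9 | bis[4-(tert-butyldimethylsilyloxy)benzoate] of 15 | COc1cc([C@H]2Oc3c(OC)cc(/C=C/COC(=O)c4ccc(O[Si](C)(C)C(C)(C)C)cc4)cc3[C@@H]2COC(=O)c2ccc(O[Si](C)(C)C(C)(C)C)cc2)cc(OC)c1O
F10 | step 7 | methyl (E)-3-[(2S,3R)-2-(3,5-dimethoxy-4-triisopropylsilyloxyphenyl)-7-methoxy-3-(triisopropylsilyloxymethyl)-2,3-dihydrobenzofuran-5-yl]acrylate | COc1cc([C@H]2Oc3c(OC)cc(/C=C/C(=O)OC)cc3[C@@H]2CO[Si](C(C)C)(C(C)C)C(C)C)cc(OC)c1O[Si](C(C)C)(C(C)C)C(C)C
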